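The route rests on cutting the O4(A)–Ca bond of ring P1 and raising Ca to a ketone. The feature exploited is that Ca is a vinylogous acetal carbon. It carries O4(A), is linked through C3(B)=C4(B) to O4(B) of ring P2, and adjoins the enolisable ring-fusion carbon Cb. Acid and Et3SiH therefore close P1, install Ca–H and let Cb equilibrate in one operation, with both centres read from the pre-set Cc. The precursor is the enantioenriched Michael adduct of 4-hydroxy-1-methylquinolin-2-one and a 3-alkylidene-pyranoquinolinedione. It has ring P2 intact, Ca as a ketone, a free enol O4(A)–H, and the side chain masked as an N-methoxy-N-methylamide.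

Key step: step 7

Labels:
- Quinolone A has C3 bonded to Cc and O4 bonded to Ca.
- Quinolone B has C3 bonded to Ca and O4 bonded to CMe2.
- Ca is the O–CH carbon, Cb is the ring-fusion CH between Ca, Cc and CMe2, and Cc is the CH that bears the side chain.
- Ring P1 contains O4(A), Ca, Cb, Cc, C3(A) and C4(A). Ring P2 contains O4(B), CMe2, Cb, Ca, C3(B) and C4(B).
- Target descriptors are Ca R, Cb S, Cc S. Ca–H, Cb–H and the side chain lie on one face of P1, so the fusion is cis and the chain is trans to CMe2.

The squaramide of step 6 is defined as the pseudo-enantiomer, quinidine- or quinine-derived, that gives the S configuration at Cc.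

Design remarks:
- Ring P2 is a β-(vinylogous acyloxy) ketone, so any enolate at Cb can expel O4(B). The alkylidene group is therefore installed through an enol silane and acid catalysis, not through a base-mediated aldol condensation.
- The self-condensing free formylacetamide is replaced by its dimethyl acetal.
- The amide chain is kept for two reasons. An ester could acylate O4(A), and a methyl ketone would compete with Ca for O4(A).

Step 1
Reactants: 1 4-hydroxy-1-methylquinolin-2(1H)-one; 2 3-methylbut-2-enoic acid
Product: 3 2,2,6-trimethyl-2,3-dihydro-4H-pyrano[3,2-c]quinoline-4,5(6H)-dione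
Conditions: P2O5/MeSO3H (1:10 w/w), 70 °C
Reagents that add atoms: none
Why: Friedel–Crafts-type C3 acylation by the mixed anhydride of 2, followed in the same medium by acid-catalysed 6-endo-trig oxa-Michael closure of O4 onto the β,β-dimethyl enone, is the standard 2,2-dimethylchroman-4-one annulation, and the dehydrating P2O5 favours acylation over C-alkylation/lactonisation.

Step 2
Reactants: 3 2,2,6-trimethyl-2,3-dihydro-4H-pyrano[3,2-c]quinoline-4,5(6H)-dione
Product: 4 2,2,6-trimethyl-4-(trimethylsilyloxy)-2H-pyrano[3,2-c]quinolin-5(6H)-one
Conditions: Me3SiOSO2CF3, Et3N, CH2Cl2, 0 °C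
Reagents that add atoms: trimethylsilyl trifluoromethanesulfonate, C[Si](C)(C)OS(=O)(=O)C(F)(F)F
Why: Soft enolisation (silyl enol ether formation) silylates the ketone oxygen before the only enolisable position C3–H2 is deprotonated, so no free enolate arises that could eject the ring oxygen by retro-oxa-Michael cleavage, and the product is a closed 2H-pyran of the stable N-methylflindersine type.

Step 3
Reactants: 5 methyl 3,3-dimethoxypropanoate
Product: 6 N,3,3-trimethoxy-N-methylpropanamide
Conditions: MeNH(OMe)·HCl, iPrMgCl, THF, −20 °C
Reagents that add atoms: N,O-dimethylhydroxylamine hydrochloride, CNOC.Cl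
Why: Aminolysis of the ester by the chloromagnesium amide made in situ (standard Weinreb amide synthesis) outpaces enolisation at this temperature and leaves the dimethyl acetal untouched.

Step 4
Reactants: 4 2,2,6-trimethyl-4-(trimethylsilyloxy)-2H-pyrano[3,2-c]quinolin-5(6H)-one; 6 N,3,3-trimethoxy-N-methylpropanamide
Product: 7 N,3-dimethoxy-N-methyl-3-(2,2,6-trimethyl-4,5-dioxo-3,4,5,6-tetrahydro-2H-pyrano[3,2-c]quinolin-3-yl)propanamide (racemic mixture of diastereomers)
Conditions: Me3SiOSO2CF3 (20 mol %), CH2Cl2, −78 °C
Reagents that add atoms: none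
Why: In this Mukaiyama aldol-type addition of an enol silane to an acetal the silyl triflate ionises 6 to its methoxycarbenium ion, which C3 of 4 attacks under base-free conditions, and the two new stereocentres are irrelevant because both are erased in step 5.

Step 5
Reactants: 7 N,3-dimethoxy-N-methyl-3-(2,2,6-trimethyl-4,5-dioxo-3,4,5,6-tetrahydro-2H-pyrano[3,2-c]quinolin-3-yl)propanamide
Product: 8 (Z)-N-methoxy-N-methyl-3-(2,2,6-trimethyl-4,5-dioxo-5,6-dihydro-2H-pyrano[3,2-c]quinolin-3(4H)-ylidene)propanamide
Conditions: 4-MeC6H4SO3H·H2O (10 mol %), 5 Å molecular sieves, toluene, 70 °C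
Reagents that add atoms: none
Why: Acid-catalysed β-elimination of methanol through the enol (the condensation half of an acid aldol condensation) is chosen because a base would eject the better leaving group O4(B) instead of methoxide whereas ring P2 is formed and persists under acid, and reversible protonation should let the alkene settle as the Z isomer with the chain turned away from the gem-dimethyl group (allylic strain).

Step 6
Reactants: 8 (Z)-alkylidene pyranoquinolinedione amide; 1 4-hydroxy-1-methylquinolin-2(1H)-one
Product: 9 (3S)-3-(4-hydroxy-1-methyl-2-oxo-1,2-dihydroquinolin-3-yl)-N-methoxy-N-methyl-3-(2,2,6-trimethyl-4,5-dioxo-3,4,5,6-tetrahydro-2H-pyrano[3,2-c]quinolin-3-yl)propanamide (Cc S; both epimers at Cb; in equilibrium with its hemiketal)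
Conditions: 3-{[3,5-bis(trifluoromethyl)phenyl]amino}-4-[(6'-methoxycinchonan-9-yl)amino]cyclobut-3-ene-1,2-dione (10 mol %; 9-epi-quinidine or 9-epi-quinine series, whichever delivers Cc S), CH2Cl2, −20 °C
Reagents that add atoms: none
Why: In this organocatalytic asymmetric Michael addition of a cyclic 1,3-dicarbonyl-type C-nucleophile to an enone the squaramide N–H bonds bind the C4/C5 dione of 8 while the quinuclidine nitrogen deprotonates 1, so C3 of 1 is guided to one face of the s-cis-locked exocyclic enone and sets Cc as S, and the unselective protonation at Cb is of no consequence.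

Step 7
Reactants: 9 Michael adduct (Cc S; Cb epimers)
Product: 13 cis-fused bis-pyran N-methoxy-N-methylamide (Ca R; Cb S; Cc S), via cyclic hemiketal 10 (not isolated), via bicyclic oxocarbenium ion 11 (not isolated), via bis-enol ether 12 (not isolated)
Conditions: CF3CO2H (10 equiv), CH2Cl2, 0 °C; then Et3SiH (1.05 equiv, slow addition), 0 °C to rt, aged before NaHCO3 quench
Reagents that add atoms: none
Why: CF3CO2H sets up the ring–chain equilibrium in which the enolic O4(A)–H adds to the Ca ketone (6-exo-trig closure of ring P1) to give hemiketal 10, loss of water gives oxocarbenium ion 11, whose charge is shared by O4(A) and, through C3(B)=C4(B), by O4(B), and Et3SiH transfers hydride to Ca. The closest known reaction type is the intramolecular reductive etherification of a hydroxy ketone (ionic hydrogenation of a cyclic hemiketal), applied to the hemiketal that warfarin-type Michael adducts form spontaneously. Cb is set by equilibration: 11 sheds and regains the Cb proton through bis-enol ether 12 faster than the slowly added silane intercepts it, so both Cb epimers of 9 enter one pool (Curtin–Hammett situation) referenced to the fixed Cc centre. Ca is set by its neighbour Cb: in 11 the Cb–H bond must stand perpendicular to the flat cation because Cc and CMe2 are both ring members, and the pseudoaxial methyl of CMe2 screens the opposite face, so hydride should enter syn to Cb–H and give the cis fusion. The required diastereomer should also be the thermodynamic one, since only with Ca–H, Cb–H and the chain on one face can O4(A) sit pseudoaxial on P2 (clear of the C2(B) carbonyl) and the chain pseudoaxial on P1 (clear of the C2(A) carbonyl and anti to CMe2), and because the Ca–O4(A) bond of 13 is a vinylogous acetal link that can re-ionise in the acid, stray Ca or Cb epimers can still drain into it during the ageing period. The step needs a single hydride transfer and inert amide and lactam groups: silane as the limiting reagent guards against over-reduction at Ca after re-ionisation, and Et3SiH/CF3CO2H does not reduce amides.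

Step 8
Reactants: 13 cis-fused bis-pyran N-methoxy-N-methylamide
Product: 14 cis-fused bis-pyran methyl ketone (Ca R; Cb S; Cc S; chain CH2C(=O)CH3)
Conditions: MeMgBr, THF, −20 to 0 °C; aq NH4Cl
Reagents that add atoms: methylmagnesium bromide, C[Mg]Br
Why: In the Weinreb ketone synthesis the chelated tetrahedral magnesium adduct survives until the quench so addition stops at the ketone, the two electron-rich 4-alkoxy-2-quinolone lactams do not compete at this temperature, and no stereocentre is touched.

Step 9
Reactants: 14 cis-fused bis-pyran methyl ketone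
Product: 15 target CNP0202276.2 (Ca R; Cb S; Cc S; chain CH2C(CH3)2OH)
Conditions: CeCl3 (anhydrous), MeMgBr, THF, −78 to 0 °C; aq NH4Cl
Reagents that add atoms: methylmagnesium bromide, C[Mg]Br
Why: Organocerium 1,2-addition uses a weakly basic, oxophilic methyl donor that adds to the enolisable methyl ketone without deprotonating it, and the neutral quench avoids acid that could let the new tertiary alcohol exchange with O4(A) at Ca.

Compound list
1 | 4-hydroxy-1-methylquinolin-2(1H)-one | Cn1c(=O)cc(O)c2ccccc21 | starting material
2 | 3-methylbut-2-enoic acid | CC(C)=CC(=O)O | starting material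
3 | 2,2,6-trimethyl-2,3-dihydro-4H-pyrano[3,2-c]quinoline-4,5(6H)-dione | Cn1c(=O)c2c(c3ccccc31)OC(C)(C)CC2=O | intermediate
4 | 2,2,6-trimethyl-4-(trimethylsilyloxy)-2H-pyrano[3,2-c]quinolin-5(6H)-one | Cn1c(=O)c2c(c3ccccc31)OC(C)(C)C=C2O[Si](C)(C)C | intermediate
5 | methyl 3,3-dimethoxypropanoate | COC(=O)CC(OC)OC | starting material
6 | N,3,3-trimethoxy-N-methylpropanamide | CON(C)C(=O)CC(OC)OC | intermediate
7 | β-methoxy ketone: pyranoquinolinedione carrying CH(OMe)CH2C(=O)N(OMe)Me at C3, racemic diastereomer mixture | Cn1c(=O)c2c(c3ccccc31)OC(C)(C)C(C(CC(=O)N(C)OC)OC)C2=O | intermediate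
8 | (Z)-3-alkylidene pyranoquinolinedione, =CH–CH2C(=O)N(OMe)Me with the chain syn to the C4 ketone | CON(C)C(=O)C/C=C1\C(=O)c2c(OC1(C)C)c1ccccc1n(C)c2=O | intermediate
9 | Michael adduct, Cc S, both Cb epimers, Ca ketone, free O4(A)–H | Cn1c(=O)c(c(O)c2ccccc21)[C@@H](CC(=O)N(C)OC)C1C(=O)c2c(OC1(C)C)c1ccccc1n(C)c2=O | intermediate
10 | cyclic hemiketal of 9 (O4(A) bonded to Ca, Ca–OH), Cc S | Cn1c(=O)c2c(c3ccccc31)OC1(O)c3c(c4ccccc4n(C)c3=O)OC(C)(C)C1[C@@H]2CC(=O)N(C)OC | intermediate
11 | bicyclic oxocarbenium ion O4(A)=Ca as trifluoroacetate, productive Cb epimer drawn | Cn1c(=O)c2c(c3ccccc31)[O+]=C1c3c(c4ccccc4n(C)c3=O)OC(C)(C)[C@H]1[C@@H]2CC(=O)N(C)OC.[O-]C(=O)C(F)(F)F | intermediate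
12 | bis-enol ether with Ca=Cb double bond (4H-pyran P1, 2H-pyran P2), Cc S | Cn1c(=O)c2c(c3ccccc31)OC1=C(C(C)(C)Oc3c1c(=O)n(C)c1ccccc31)[C@@H]2CC(=O)N(C)OC | intermediate
13 | cis-fused bis-pyran with chain CH2C(=O)N(OMe)Me, Ca R, Cb S, Cc S | Cn1c(=O)c2c(c3ccccc31)O[C@H]1c3c(c4ccccc4n(C)c3=O)OC(C)(C)[C@H]1[C@@H]2CC(=O)N(C)OC | intermediate
14 | cis-fused bis-pyran with chain CH2C(=O)CH3, Ca R, Cb S, Cc S | Cn1c(=O)c2c(c3ccccc31)O[C@H]1c3c(c4ccccc4n(C)c3=O)OC(C)(C)[C@H]1[C@@H]2CC(C)=O | intermediate
15 | CNP0202276.2, cis-fused bis-pyran with chain CH2C(CH3)2OH, Ca R, Cb S, Cc S | Cn1c(=O)c2c(c3ccccc31)O[C@H]1c3c(c4ccccc4n(C)c3=O)OC(C)(C)[C@H]1[C@@H]2CC(C)(C)O | target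

Total step count: 9. Longest linear sequence: 8 (steps 1, 2, 4, 5, 6, 7, 8, 9).

Steps most likely to fail

1. Step 7. Several things may go wrong:
- Hydride transfer may outrun the Cb equilibration.
- Hydride may be delivered on the face of Ca anti to Cb–H, which is torsionally the easier approach.
- Re-ionisation at Ca while silane is still present may lead to over-reduction.
- The acid may open ring P2 by retro-oxa-Michael cleavage, followed by reclosure through O4(A).

   The fallback sets out from 9. Catalytic 4-MeC6H4SO3H·H2O in toluene with azeotropic removal of water is used to isolate the bis-enol ether 12 (no compound outside the list is made, F0). This is then hydrogenated with [Ir(cod)(PCy3)(py)]PF6 under H2 in CH2Cl2. The amide carbonyl binds the cationic iridium centre, so both hydrogens add syn across Ca=Cb from the face that carries the chain. That is the required Ca–H/Cb–H/chain relationship, and the route is rejoined at 13.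

2. Step 6. Several things may go wrong:
- Reversible addition may erode the enantioselectivity.
- γ-Deprotonation next to the amide may move the double bond out of conjugation with the ketone.
- The transient enolate may expel O4(B) and open ring P2 under amine catalysis.

   The fallback sets out from 1 and 8. Compound 1 is silylated with (Me3Si)2NH to 1-methyl-4-(trimethylsilyloxy)quinolin-2(1H)-one F1. F1 is added to 8 in a base-free Mukaiyama–Michael reaction catalysed by Cu(OTf)2 and 2,2'-(propane-2,2-diyl)bis(4-tert-butyl-4,5-dihydro-1,3-oxazole), used as the enantiomer that delivers 9, in CH2Cl2, with (CF3)2CHOH as silyl acceptor. The C4/C5 dione of 8 chelates the divalent copper centre and fixes the enone face. The route is rejoined at 9.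

3. Step 5. Loss of methanol may be slower than acid-induced opening of ring P2 or migration of the new double bond toward the amide. The fallback sets out from 4 and 6.
- The acetal of 6 is hydrolysed (CF3CO2H, H2O, CH2Cl2, 0 °C) to N-methoxy-N-methyl-3-oxopropanamide F2, which is used at once.
- A Mukaiyama aldol addition of 4 (BF3·OEt2, CH2Cl2, −78 °C) gives the β-hydroxy ketone F3.
- MeSO2Cl/Et3N at 0 °C converts F3 into the β-mesyloxy ketone F4. This eliminates in the same flask because sulfonate is a far better leaving group than O4(B).
- The route is rejoined at 8.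

Further compounds
F0 | step 7 | none | none
F1 | step 6 | 1-methyl-4-(trimethylsilyloxy)quinolin-2(1H)-one | Cn1c(=O)cc(O[Si](C)(C)C)c2ccccc21
F2 | step 5 | N-methoxy-N-methyl-3-oxopropanamide | CON(C)C(=O)CC=O
F3 | step 5 | 3-hydroxy-N-methoxy-N-methyl-3-(2,2,6-trimethyl-4,5-dioxo-3,4,5,6-tetrahydro-2H-pyrano[3,2-c]quinolin-3-yl)propanamide, racemic diastereomer mixture | Cn1c(=O)c2c(c3ccccc31)OC(C)(C)C(C(O)CC(=O)N(C)OC)C2=O
F4 | step 5 | methanesulfonate of F3 | Cn1c(=O)c2c(c3ccccc31)OC(C)(C)C(C(CC(=O)N(C)OC)OS(C)(=O)=O)C2=O
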